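The target is cut at C5–C6 and C5'–C6' of its two benzene rings (chroman numbering, primes for the second half). The bridge carbon with C6, C7, C6' and C7' is a 3-(5-methylhexyl)glutaryl unit. C8, C8a, C4a, C5 and each pyran ring (O1 to C4) come from a cyclised prenylacetoacetate, so the O1–C8a bond exists before any arene. One base-mediated operation closes and aromatises both benzene rings by twofold Dieckmann-type attack of C6/C6' on the C5/C5' esters. The precursor is a symmetric bis(keto ester): two 2-pyranylmethyl ketone arms, each with a methyl ester on the dihydropyran, flank the alkylated bridge. Twofold C8 acylation with (R)-2-methylbutanoyl chloride finishes the synthesis.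

Key step: step 6

Remark: 6-methylheptanal and (R)-2-methylbutanoic acid are taken as purchasable. Both side-chain stereocentres of the target are (R) and come from the acid; the bridge carbon carries two identical arms and is not stereogenic, so the route creates no stereocentre.

Step 1
Reactants: 1 methyl acetoacetate; 2 prenyl bromide (1-bromo-3-methylbut-2-ene)
Product: 3 methyl 2-acetyl-5-methylhex-4-enoate (racemic)
Conditions: 1 (1.2 equiv), NaH (1.1 equiv), THF, 0 °C; then 2 (1.0 equiv), 0 °C to rt
Reagents that add atoms: none
Why: Acetoacetic ester alkylation, an SN2 reaction of the sodium enolate at carbon with a primary allylic bromide; the slight excess of 1 should suppress dialkylation, and the new stereocentre is racemic and disappears in step 2.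

Step 2
Reactants: 3 methyl 2-acetyl-5-methylhex-4-enoate
Product: 4 methyl 2,6,6-trimethyl-5,6-dihydro-4H-pyran-3-carboxylate
Conditions: TfOH (5 mol%), CH2Cl2, 0 °C to rt
Reagents that add atoms: none
Why: Acid-catalysed intramolecular hydroalkoxylation, known for 2-prenyl-1,3-dicarbonyl compounds: Markovnikov protonation of the trisubstituted alkene gives a tertiary cation that the ketone (enol) oxygen traps in a six-membered closure, leaving the conjugated β-alkoxy acrylate.

Step 3
Reactants: 5 6-methylheptanal; 6 diethyl malonate
Product: 8 3-(5-methylhexyl)pentanedioic acid, via tetraester 7 (not isolated)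
Conditions: 6 (2.2 equiv), piperidine (cat.), AcOH (cat.), EtOH, rt to 60 °C; then 6 M HCl, reflux
Reagents that add atoms: water, O
Why: Knoevenagel condensation followed by Michael addition of a second malonate gives the alkylidene bismalonate, and acid hydrolysis with twofold decarboxylation is the classical route to 3-alkylglutaric acids; C3 carries two identical arms, so no stereocentre arises.

Step 4
Reactants: 8 3-(5-methylhexyl)pentanedioic acid
Product: 10 N1,N5-dimethoxy-N1,N5-dimethyl-3-(5-methylhexyl)pentanediamide, via diacid dichloride 9 (not isolated)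
Conditions: (COCl)2 (2.5 equiv), DMF (cat.), CH2Cl2, 0 °C to rt, evaporate; then MeNH(OMe)·HCl (2.4 equiv), pyridine, CH2Cl2, 0 °C to rt
Reagents that add atoms: N,O-dimethylhydroxylamine hydrochloride, CNOC.Cl
Why: Routine acid chloride formation and amidation; the bis(Weinreb amide) is chosen as the activated glutarate because each ketone is released only on work-up, which excludes over-addition and the six-membered enol lactone that a glutaryl dichloride would form after the first acylation.

Step 5
Reactants: 4 methyl 2,6,6-trimethyl-5,6-dihydro-4H-pyran-3-carboxylate; 10 N1,N5-dimethoxy-N1,N5-dimethyl-3-(5-methylhexyl)pentanediamide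
Product: 12 dimethyl 2,2'-[4-(5-methylhexyl)-2,6-dioxoheptane-1,7-diyl]bis(6,6-dimethyl-5,6-dihydro-4H-pyran-3-carboxylate), via lithium dienolate 11 (not isolated)
Conditions: 4 (2.8 equiv), LiN(i-Pr)2 (2.7 equiv, commercial solution), THF, −78 °C; then 10 (1.0 equiv), −78 to −20 °C; aq. NH4Cl
Reagents that add atoms: none
Why: The amide base removes a γ-proton from the C2 methyl group of the β-alkoxy acrylate (as in the lithiation of 6-methyl-1,3-dioxin-4-ones and 4-methoxy-6-methyl-2-pyranones), and the dienolate is acylated at its γ-carbon, the α-carbon being fully substituted, by both amide groups in a vinylogous Claisen-type Weinreb ketone synthesis; the chelated tetrahedral intermediates persist until the quench, so the acidic C8 protons of 12 never meet the dienolate.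

Step 6
Reactants: 12 dimethyl 2,2'-[4-(5-methylhexyl)-2,6-dioxoheptane-1,7-diyl]bis(6,6-dimethyl-5,6-dihydro-4H-pyran-3-carboxylate)
Product: 15 6,6'-(6-methylheptane-1,1-diyl)bis(2,2-dimethylchromane-5,7-diol), via disodium bis-enolate 13 (not isolated), via monocyclised trisodium salt 14 (not isolated)
Conditions: 12 added slowly to NaH (8 equiv), DME, 0 °C to rt, then reflux; degassed 1 M HCl, 0 °C
Reagents that add atoms: none
Why: NaH first removes the doubly activated C8 and C8' protons, which masks both ketones as extended enolates so that the two arms cannot undergo a 1,5-diketone aldol condensation, and on heating it reaches the C6 and C6' protons; each terminal C6 carbanion should then add to its own ester carbon C5, methoxide leaves, and loss of the remaining C6 proton gives the resorcinolate, which makes each closure irreversible. The closest known reaction types are the Dieckmann-type Claisen cyclisation of 3,5-dioxoalkanoates to phloroglucinols and the NaH-mediated acylation of 1,3-dicarbonyl anions at their terminal carbon by esters. Each benzene ring closes in a six-membered (enolendo)-exo-trig acyl substitution across the C8a=C4a double bond, whose ring-locked geometry holds C8 and C5 cis. No stereocentre is formed, and the bridge carbon stays non-stereogenic because both arms are identical. The step needs C-acylation to win over O-acylation by the C7 enolate oxygen (fused 2-pyranone) and closure within one arm to win over closure between arms: the NaOCH3 set free should reopen any enol lactone while the phenoxide is a sink, and attack of C6 on C5' would need an eight-membered ring. Because O1 is already bonded to C8a, the position of the pyran oxygen relative to the bridge is fixed by connectivity and not by a late prenyl cyclisation.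

Step 7
Reactants: 16 (R)-2-methylbutanoic acid
Product: 17 (R)-2-methylbutanoyl chloride
Conditions: (COCl)2 (1.05 equiv), DMF (cat.), CH2Cl2, 0 °C to rt; used as a CH2Cl2 solution
Reagents that add atoms: oxalyl chloride, ClC(=O)C(=O)Cl
Why: Vilsmeier-type chlorination of a carboxylic acid; no amine base is present, so no ketene can form and the α-stereocentre should keep its (R) configuration.

Step 8
Reactants: 15 6,6'-(6-methylheptane-1,1-diyl)bis(2,2-dimethylchromane-5,7-diol); 17 (R)-2-methylbutanoyl chloride
Product: 18 (2R,2'R)-1,1'-[(6-methylheptane-1,1-diyl)bis(5,7-dihydroxy-2,2-dimethylchromane-6,8-diyl)]bis(2-methylbutan-1-one), the target CNP0324275.1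
Conditions: 17 (2.4 equiv), AlCl3 (8 equiv), CH2Cl2/MeNO2, 0 °C to rt; ice, 1 M HCl
Reagents that add atoms: none
Why: Friedel–Crafts acylation (any aryl ester formed should follow by Fries rearrangement) at C8 and C8', the only unsubstituted ring positions, each activated by O1 and 7-OH (ortho) and 5-OH (para); both stereocentres come unchanged from 17, since neither the acylium ion nor the AlCl3-complexed ketone should enolise at or below room temperature without base, and the cold, short reaction is meant to spare the chroman ethers and the diarylmethine bridge.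

Compound list
1 | methyl acetoacetate | CC(=O)CC(=O)OC | starting material
2 | prenyl bromide (1-bromo-3-methylbut-2-ene) | CC(C)=CCBr | starting material
3 | methyl 2-acetyl-5-methylhex-4-enoate (racemic) | CC(=O)C(CC=C(C)C)C(=O)OC | intermediate
4 | methyl 2,6,6-trimethyl-5,6-dihydro-4H-pyran-3-carboxylate | CC1=C(C(=O)OC)CCC(C)(C)O1 | intermediate
5 | 6-methylheptanal | CC(C)CCCCC=O | starting material
6 | diethyl malonate | CCOC(=O)CC(=O)OCC | starting material
7 | tetraethyl 2-(5-methylhexyl)propane-1,1,3,3-tetracarboxylate (formed in the flask) | CCOC(=O)C(C(=O)OCC)C(CCCCC(C)C)C(C(=O)OCC)C(=O)OCC | intermediate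
8 | 3-(5-methylhexyl)pentanedioic acid | CC(C)CCCCC(CC(=O)O)CC(=O)O | intermediate
9 | 3-(5-methylhexyl)pentanedioyl dichloride (formed in the flask) | CC(C)CCCCC(CC(=O)Cl)CC(=O)Cl | intermediate
10 | N1,N5-dimethoxy-N1,N5-dimethyl-3-(5-methylhexyl)pentanediamide | CC(C)CCCCC(CC(=O)N(C)OC)CC(=O)N(C)OC | intermediate
11 | lithium dienolate of 4 (2-methylidene pyran, ester enolate; formed in the flask) | [Li+].C=C1OC(C)(C)CCC1=C([O-])OC | intermediate
12 | dimethyl 2,2'-[4-(5-methylhexyl)-2,6-dioxoheptane-1,7-diyl]bis(6,6-dimethyl-5,6-dihydro-4H-pyran-3-carboxylate) | CC(C)CCCCC(CC(=O)CC1=C(C(=O)OC)CCC(C)(C)O1)CC(=O)CC1=C(C(=O)OC)CCC(C)(C)O1 | intermediate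
13 | disodium bis(C7/C8 enolate) of 12 (formed in the flask) | [Na+].[Na+].CC(C)CCCCC(CC([O-])=CC1=C(C(=O)OC)CCC(C)(C)O1)CC([O-])=CC1=C(C(=O)OC)CCC(C)(C)O1 | intermediate
14 | trisodium salt with one chroman ring closed and the second arm still an enolised keto ester (formed in the flask) | [Na+].[Na+].[Na+].CC(C)CCCCC(CC([O-])=CC1=C(C(=O)OC)CCC(C)(C)O1)c1c([O-])c2c(cc1[O-])OC(C)(C)CC2 | intermediate
15 | 6,6'-(6-methylheptane-1,1-diyl)bis(2,2-dimethylchromane-5,7-diol) | CC(C)CCCCC(c1c(O)c2c(cc1O)OC(C)(C)CC2)c1c(O)c2c(cc1O)OC(C)(C)CC2 | intermediate
16 | (R)-2-methylbutanoic acid | CC[C@@H](C)C(=O)O | starting material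
17 | (R)-2-methylbutanoyl chloride | CC[C@@H](C)C(=O)Cl | intermediate
18 | (2R,2'R)-1,1'-[(6-methylheptane-1,1-diyl)bis(5,7-dihydroxy-2,2-dimethylchromane-6,8-diyl)]bis(2-methylbutan-1-one) | CC[C@@H](C)C(=O)c1c(O)c(C(CCCCC(C)C)c2c(O)c3c(c(C(=O)[C@H](C)CC)c2O)OC(C)(C)CC3)c(O)c2c1OC(C)(C)CC2 | target

Total step count: 8 steps (in-flask species 7, 9, 11, 13 and 14 are not counted).
Longest linear sequence: 5 steps (steps 3, 4, 5, 6, 8 from 6-methylheptanal, or steps 1, 2, 5, 6, 8 from methyl acetoacetate).

Steps most likely to fail

Step 6. Once C8 is enolised, the ester is deactivated by conjugation and the C6 protons are far less acidic, so the closure may be slow. Lactonisation through the C7 enolate oxygen, aldol condensation between the arms if a ketone is unmasked, or a stall after the first ring are the competing processes. A low-temperature polyanion variant with a lithium amide would be tried first. The fallback gives up arene construction and bridges ready-made rings. Phloroglucinol is condensed with 2-methylbut-3-en-2-ol (BF3·OEt2, dioxane) to 2,2-dimethylchromane-5,7-diol F1. F1 is acylated with 17 (AlCl3, CH2Cl2/MeNO2) and the product is separated from its 6-acyl isomer to give (2R)-1-(5,7-dihydroxy-2,2-dimethylchroman-8-yl)-2-methylbutan-1-one F2. Two equivalents of F2 are then condensed with aldehyde 5 at C6, the only free ring position (TsOH cat., THF). This fallback sets out from 5 and 17 and comes back to the route at 18.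

Step 5. Proton transfer from the amide to the dienolate, attack through the α-carbon, or addition to only one amide group may lower the efficiency of the twofold coupling. The fallback forms the C7–C8 bonds with an acetoacetate dianion and closes the pyrans afterwards. Compound 3 is converted to its dianion (NaH, then n-BuLi, THF, 0 °C) and acylated at the terminal methyl group by 10 to give dimethyl 7-(5-methylhexyl)-2,12-bis(3-methylbut-2-en-1-yl)-3,5,9,11-tetraoxotridecanedioate F3. Both prenyl groups of F3 are then cyclised onto the neighbouring enol oxygens with catalytic TfOH as in step 2. Any exocyclic enol-ether tautomer formed gives the same anions in step 6. This fallback sets out from 3 and 10 and comes back at 12.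

Step 8. Under the Lewis acid the side-chain stereocentres may erode by enolisation. The bridge may be cleaved by ipso-protonation, a chroman ring may open and reclose onto the other oxygen, or two phenols across the bridge may dehydrate to a xanthene. The fallback introduces the acyl groups through aryl anions. Compound 15 is protected (MOMCl, i-Pr2NEt, CH2Cl2) as 6,6'-(6-methylheptane-1,1-diyl)bis[5,7-bis(methoxymethoxy)-2,2-dimethylchromane] F4. Both C8–H, the only ring hydrogens and each flanked by two oxygen substituents, are lithiated (n-BuLi, TMEDA, THF, 0 °C). The dilithio species is quenched with (2R)-N-methoxy-N,2-dimethylbutanamide F5, made from 17 and MeNH(OMe)·HCl with pyridine, to give the tetrakis(methoxymethyl) ether of the target F6. Mild acidic methanolysis (HCl, MeOH, rt to 40 °C) removes the protecting groups. This fallback sets out from 15 and 17 and comes back at 18.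

Further compounds
F1 | step 6 | 2,2-dimethylchromane-5,7-diol | CC1(C)CCc2c(O)cc(O)cc2O1
F2 | step 6 | (2R)-1-(5,7-dihydroxy-2,2-dimethylchroman-8-yl)-2-methylbutan-1-one | CC[C@@H](C)C(=O)c1c(O)cc(O)c2c1OC(C)(C)CC2
F3 | step 5 | dimethyl 7-(5-methylhexyl)-2,12-bis(3-methylbut-2-en-1-yl)-3,5,9,11-tetraoxotridecanedioate | CC(C)CCCCC(CC(=O)CC(=O)C(CC=C(C)C)C(=O)OC)CC(=O)CC(=O)C(CC=C(C)C)C(=O)OC
F4 | step 8 | 6,6'-(6-methylheptane-1,1-diyl)bis[5,7-bis(methoxymethoxy)-2,2-dimethylchromane] | CC(C)CCCCC(c1c(OCOC)c2c(cc1OCOC)OC(C)(C)CC2)c1c(OCOC)c2c(cc1OCOC)OC(C)(C)CC2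
F5 | step 8 | (2R)-N-methoxy-N,2-dimethylbutanamide | CC[C@@H](C)C(=O)N(C)OC
F6 | step 8 | (2R,2'R)-1,1'-{(6-methylheptane-1,1-diyl)bis[5,7-bis(methoxymethoxy)-2,2-dimethylchromane-6,8-diyl]}bis(2-methylbutan-1-one) | CC[C@@H](C)C(=O)c1c(OCOC)c(C(CCCCC(C)C)c2c(OCOC)c3c(c(C(=O)[C@H](C)CC)c2OCOC)OC(C)(C)CC3)c(OCOC)c2c1OC(C)(C)CC2
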